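**Plan**

Ring numbering used throughout: C1 carries the aroyl group, C2 the prenyl group, C3 the methyl group (C3=C4), C5 is CH2, C6 carries phenyl.
- Cuts: first the aryl–C(=O) bond (aryllithium plus cyclohexenecarbaldehyde), then the ring bond C1–C2.
- Enabling feature: C(=O)–C1–C2–C3=C4 is a γ,δ-unsaturated carbonyl unit, and C4 is tied to C1 through C5–C6. Joining the carbonyl carbon to C4 through oxygen gives a six-membered lactone, a ring absent from the target, whose silyl ketene acetal can only form C1–C2 by a [3,3] shift.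
- Forward: (E)-dienal → (R)-6-alkenyl-5,6-dihydropyran-2-one → trans-4-phenyl lactone → Ireland–Claisen ring contraction closes the cyclohexene → ester, aldehyde, aryl ketone.
- Stereochemistry: the carbinol centre comes from a reagent-controlled allylboration, and C6 from conjugate arylation anti to it. C2 comes by chirality transfer through the tether-enforced boat with the (E)-alkene. C1 emerges cis to both neighbours and is corrected by base equilibration of the ester to the all-equatorial epimer.
- The lactone C–O bond and its stereocentre are consumed in the key step.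

Key step: step 7

Assumption: the allylborane built from (−)-α-pinene is taken to add to the aldehyde face that gives the (R)-carbinol 6; if the sense were opposite, the antipodal reagent would be used and nothing else changes.

**Route**

Step 1
Reactants: 1 prop-2-yn-1-ol; 2 1-chloro-3-methylbut-2-ene
Product: 4 (2E)-2,6-dimethylhepta-2,5-dien-1-ol, via alkenylalane 3 (not isolated)
Conditions: Me3Al (3 equiv), Cp2ZrCl2 (0.25 equiv), CH2Cl2, 0 °C to rt; then 2, Pd(PPh3)4 (3 mol%), THF, rt; cold 1 M HCl work-up
Reagents that add atoms: trimethylaluminium, C[Al](C)C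
Why: Negishi syn-carboalumination puts methyl on the internal and aluminium on the terminal alkyne carbon, and the zerovalent-palladium-catalysed allylation of the alkenylalane at the unhindered allyl terminus proceeds with retention, which should fix the (E)-trisubstituted alkene of the skipped diene.

Step 2
Reactants: 4 (2E)-2,6-dimethylhepta-2,5-dien-1-ol
Product: 5 (2E)-2,6-dimethylhepta-2,5-dienal
Conditions: TEMPO (10 mol%), PhI(OAc)2 (1.1 equiv), CH2Cl2, rt
Reagents that add atoms: none
Why: oxoammonium-mediated oxidation of a primary allylic alcohol stops at the aldehyde under neutral conditions, so neither the (E) geometry nor the skipped diene should move.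

Step 3
Reactants: 5 (2E)-2,6-dimethylhepta-2,5-dienal
Product: 6 (4R,5E)-5,9-dimethyldeca-1,5,8-trien-4-ol
Conditions: Ipc2B(allyl) derived from (−)-α-pinene (salt-free, 1.3 equiv), Et2O, −78 °C; then 3 M NaOH, 30% H2O2, 0 °C to rt
Reagents that add atoms: B-allyldiisopinocampheylborane from (−)-α-pinene, C=CCB([C@H]1C[C@H]2C[C@@H]([C@@H]1C)C2(C)C)[C@H]3C[C@H]4C[C@@H]([C@@H]3C)C4(C)C
Why: Brown allylboration through a closed chair (Zimmerman–Traxler) transition state in which the isopinocampheyl groups select the aldehyde face, which is expected to set the (R)-carbinol under reagent control.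

Step 4
Reactants: 6 (4R,5E)-5,9-dimethyldeca-1,5,8-trien-4-ol; 7 prop-2-enoyl chloride
Product: 8 (4R,5E)-5,9-dimethyldeca-1,5,8-trien-4-yl prop-2-enoate
Conditions: 7 (1.2 equiv), Et3N (1.5 equiv), DMAP (5 mol%), CH2Cl2, 0 °C
Reagents that add atoms: none
Why: DMAP-catalysed O-acylation of the secondary alcohol, which does not touch the stereocentre.

Step 5
Reactants: 8 (4R,5E)-5,9-dimethyldeca-1,5,8-trien-4-yl prop-2-enoate
Product: 9 (6R)-6-[(2E)-6-methylhepta-2,5-dien-2-yl]-5,6-dihydro-2H-pyran-2-one
Conditions: second-generation Grubbs catalyst RuCl2(=CHPh)(H2IMes)(PCy3) (5 mol%), CH2Cl2 (5 mM), 40 °C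
Reagents that add atoms: none
Why: ring-closing metathesis joins the acrylate and the terminal vinyl group; the trisubstituted alkenes are poor partners and the (E) geometry of the nearer one excludes a competing ring.

Step 6
Reactants: 9 (6R)-6-[(2E)-6-methylhepta-2,5-dien-2-yl]-5,6-dihydro-2H-pyran-2-one; 10 phenylboronic acid
Product: 11 (4S,6R)-6-[(2E)-6-methylhepta-2,5-dien-2-yl]-4-phenyloxan-2-one
Conditions: [Rh(OH)(cod)]2 (2.5 mol%), 10 (2 equiv), dioxane/H2O (10:1), 40 °C
Reagents that add atoms: none
Why: Hayashi–Miyaura conjugate arylation, in which the aryl-rhodium species should add to C4 of the half-chair lactone on the face anti to the pseudoequatorial C6 alkenyl group, giving the trans-4,6-disubstituted lactone (4S) by substrate control.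

Step 7
Reactants: 11 (4S,6R)-6-[(2E)-6-methylhepta-2,5-dien-2-yl]-4-phenyloxan-2-one
Product: 14 (1R,2S,6S)-3-methyl-2-(3-methylbut-2-en-1-yl)-6-phenylcyclohex-3-ene-1-carboxylic acid, via silyl ketene acetal 12 (not isolated), via trimethylsilyl ester 13 (not isolated)
Conditions: LiN(iPr)2 (1.3 equiv), Me3SiCl/Et3N (1:1, 3 equiv, present during enolisation), THF, −78 °C to rt; solvent exchange to PhMe, 105 °C; dilute aqueous HCl work-up
Reagents that add atoms: none
Why: LiN(iPr)2 with Me3SiCl present traps the lactone enolate as the cyclic silyl ketene acetal 12, an allyl vinyl ether whose six reacting atoms are C1=C(OSi)–O–C4–C3=C2; on heating, a concerted suprafacial [3,3]-sigmatropic shift should form C1–C2, break the lactone C4–O bond and move the alkene to C3=C4, giving silyl ester 13 and, after hydrolysis, acid 14. The reaction type is the Ireland–Claisen ring contraction of a 6-alkenyl lactone, closest in kind to the rearrangements of alkenyl-substituted lactone and dioxanone silyl ketene acetals to cyclohexenes and dihydropyrans. The cyclohexene closes in a 6-(enolexo)-endo-trig sense, and because C5–C6 ties C1 to C4 only a boat transition state shaped like bicyclo[2.2.2]octene is possible, a chair requiring a trans-cyclohexene. C1 is set because the new bond must form on the lactone face that carries the alkenyl group, which leaves the carboxyl on the face of the departed oxygen and cis to the phenyl group of the trans-lactone; C2 is set by the (E)-alkene, whose prenyl arm takes the outer position of the boat and ends cis to the carboxyl, so the carbinol configuration is transferred to C1 and C2 (1R,2S) while C6 is untouched. The step needs enolisation without Claisen self-condensation and a single alkene geometry: silylation in situ at −78 °C should secure the first, the carboalumination of step 1 the second, and attack at C2 rather than C4 is inherent in the sigmatropic topology.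

Step 8
Reactants: 14 (1R,2S,6S)-3-methyl-2-(3-methylbut-2-en-1-yl)-6-phenylcyclohex-3-ene-1-carboxylic acid
Product: 16 methyl (1S,2S,6S)-3-methyl-2-(3-methylbut-2-en-1-yl)-6-phenylcyclohex-3-ene-1-carboxylate, via all-cis methyl ester 15 (not isolated)
Conditions: Me3SiCHN2 (1.5 equiv), MeOH/PhMe (1:4), 0 °C; then NaOMe (1 equiv), MeOH, 65 °C
Reagents that add atoms: (trimethylsilyl)diazomethane, C[Si](C)(C)C=[N+]=[N-]; sodium methoxide (degenerate exchange of the methoxy group), C[O-].[Na+]
Why: esterification followed by reversible enolate formation at C1, the only acidic C–H, should let the axial ester of 15, wedged between the cis-equatorial prenyl and phenyl groups, relax to the all-equatorial epimer 16 under thermodynamic control (base-mediated epimerisation), residual 15 being separable and resubmitted.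

Step 9
Reactants: 16 methyl (1S,2S,6S)-3-methyl-2-(3-methylbut-2-en-1-yl)-6-phenylcyclohex-3-ene-1-carboxylate
Product: 17 (1S,2S,6S)-3-methyl-2-(3-methylbut-2-en-1-yl)-6-phenylcyclohex-3-ene-1-carbaldehyde
Conditions: iBu2AlH (1.1 equiv), CH2Cl2, −78 °C; aqueous potassium sodium tartrate work-up
Reagents that add atoms: none
Why: the tetrahedral aluminium hemiacetal of a hindered α-branched ester should persist at −78 °C and release the aldehyde only on work-up (partial ester reduction), the non-basic conditions leaving C1 unchanged.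

Step 10
Reactants: 18 3-hydroxy-4,5-dimethoxybenzaldehyde
Product: 20 4,5-dimethoxybenzene-1,3-diol, via aryl formate 19 (not isolated)
Conditions: mCPBA (1.3 equiv), CH2Cl2, 0 °C to rt; then K2CO3 (cat.), MeOH, rt
Reagents that add atoms: 3-chloroperoxybenzoic acid, O=C(OO)c1cccc(Cl)c1
Why: Baeyer–Villiger (Dakin-type) oxidation in which the electron-rich trioxygenated aryl group migrates, followed by methanolysis of the formate to the phenol.

Step 11
Reactants: 20 4,5-dimethoxybenzene-1,3-diol
Product: 21 1,2-dimethoxy-3,5-bis(methoxymethoxy)benzene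
Conditions: MOMCl (2.5 equiv), iPr2NEt (3 equiv), CH2Cl2, 0 °C to rt
Reagents that add atoms: chloromethyl methyl ether, COCCl
Why: O-alkylation of both phenols installs two acetal groups that protect the phenols and direct the later metalation.

Step 12
Reactants: 21 1,2-dimethoxy-3,5-bis(methoxymethoxy)benzene; 17 (1S,2S,6S)-3-methyl-2-(3-methylbut-2-en-1-yl)-6-phenylcyclohex-3-ene-1-carbaldehyde
Product: 23 [3,4-dimethoxy-2,6-bis(methoxymethoxy)phenyl][(1S,2S,6S)-3-methyl-2-(3-methylbut-2-en-1-yl)-6-phenylcyclohex-3-en-1-yl]methanol (both carbinol epimers), via aryllithium 22 (not isolated)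
Conditions: n-BuLi (1.1 equiv), TMEDA (1.1 equiv), THF, 0 °C, 1 h; then 17 (0.8 equiv), −78 °C; aqueous NH4Cl
Reagents that add atoms: none
Why: directed ortho-metalation at the ring position flanked by both OMOM groups, then 1,2-addition of the aryllithium to the aldehyde at −78 °C, where addition should outrun deprotonation at C1; the new carbinol centre is removed in step 13.

Step 13
Reactants: 23 [3,4-dimethoxy-2,6-bis(methoxymethoxy)phenyl][(1S,2S,6S)-3-methyl-2-(3-methylbut-2-en-1-yl)-6-phenylcyclohex-3-en-1-yl]methanol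
Product: 24 [3,4-dimethoxy-2,6-bis(methoxymethoxy)phenyl][(1S,2S,6S)-3-methyl-2-(3-methylbut-2-en-1-yl)-6-phenylcyclohex-3-en-1-yl]methanone
Conditions: Dess–Martin periodinane (1.5 equiv), CH2Cl2, rt
Reagents that add atoms: none
Why: Dess–Martin oxidation of the hindered secondary alcohol under near-neutral conditions, which should leave the alkenes, the acetals and C1 untouched.

Step 14
Reactants: 24 [3,4-dimethoxy-2,6-bis(methoxymethoxy)phenyl][(1S,2S,6S)-3-methyl-2-(3-methylbut-2-en-1-yl)-6-phenylcyclohex-3-en-1-yl]methanone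
Product: 25 (2,6-dihydroxy-3,4-dimethoxyphenyl)[(1S,2S,6S)-3-methyl-2-(3-methylbut-2-en-1-yl)-6-phenylcyclohex-3-en-1-yl]methanone
Conditions: 3 M aqueous HCl, MeOH, 40 °C
Reagents that add atoms: none
Why: acid-catalysed acetal exchange frees both phenols ortho to the ketone, and C1 already holds its thermodynamically preferred configuration, so acid should not change it.

**Compound list**

1 | prop-2-yn-1-ol | C#CCO | starting material
2 | 1-chloro-3-methylbut-2-ene | CC(C)=CCCl | starting material
3 | [(1E)-3-(dimethylalumanyloxy)-2-methylprop-1-en-1-yl]dimethylalumane | C[Al](C)OC/C(C)=C/[Al](C)C | intermediate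
4 | (2E)-2,6-dimethylhepta-2,5-dien-1-ol | OC/C(C)=C/CC=C(C)C | intermediate
5 | (2E)-2,6-dimethylhepta-2,5-dienal | O=C/C(C)=C/CC=C(C)C | intermediate
6 | (4R,5E)-5,9-dimethyldeca-1,5,8-trien-4-ol | C=CC[C@@H](O)/C(C)=C/CC=C(C)C | intermediate
7 | prop-2-enoyl chloride | C=CC(=O)Cl | starting material
8 | (4R,5E)-5,9-dimethyldeca-1,5,8-trien-4-yl prop-2-enoate | C=CC(=O)O[C@H](CC=C)/C(C)=C/CC=C(C)C | intermediate
9 | (6R)-6-[(2E)-6-methylhepta-2,5-dien-2-yl]-5,6-dihydro-2H-pyran-2-one | O=C1C=CC[C@H](/C(C)=C/CC=C(C)C)O1 | intermediate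
10 | phenylboronic acid | OB(O)c1ccccc1 | starting material
11 | (4S,6R)-6-[(2E)-6-methylhepta-2,5-dien-2-yl]-4-phenyloxan-2-one (phenyl and alkenyl trans) | O=C1C[C@@H](c2ccccc2)C[C@H](/C(C)=C/CC=C(C)C)O1 | intermediate
12 | trimethyl{[(2R,4S)-2-[(2E)-6-methylhepta-2,5-dien-2-yl]-4-phenyl-3,4-dihydro-2H-pyran-6-yl]oxy}silane | C[Si](C)(C)OC1=C[C@@H](c2ccccc2)C[C@H](/C(C)=C/CC=C(C)C)O1 | intermediate
13 | trimethylsilyl (1R,2S,6S)-3-methyl-2-(3-methylbut-2-en-1-yl)-6-phenylcyclohex-3-ene-1-carboxylate | C[Si](C)(C)OC(=O)[C@@H]1[C@H](CC=C(C)C)C(C)=CC[C@@H]1c1ccccc1 | intermediate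
14 | (1R,2S,6S)-3-methyl-2-(3-methylbut-2-en-1-yl)-6-phenylcyclohex-3-ene-1-carboxylic acid (carboxyl, prenyl and phenyl all cis) | OC(=O)[C@@H]1[C@H](CC=C(C)C)C(C)=CC[C@@H]1c1ccccc1 | intermediate
15 | methyl (1R,2S,6S)-3-methyl-2-(3-methylbut-2-en-1-yl)-6-phenylcyclohex-3-ene-1-carboxylate (all cis) | COC(=O)[C@@H]1[C@H](CC=C(C)C)C(C)=CC[C@@H]1c1ccccc1 | intermediate
16 | methyl (1S,2S,6S)-3-methyl-2-(3-methylbut-2-en-1-yl)-6-phenylcyclohex-3-ene-1-carboxylate (ester trans to prenyl and to phenyl) | COC(=O)[C@H]1[C@H](CC=C(C)C)C(C)=CC[C@@H]1c1ccccc1 | intermediate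
17 | (1S,2S,6S)-3-methyl-2-(3-methylbut-2-en-1-yl)-6-phenylcyclohex-3-ene-1-carbaldehyde | O=C[C@H]1[C@H](CC=C(C)C)C(C)=CC[C@@H]1c1ccccc1 | intermediate
18 | 3-hydroxy-4,5-dimethoxybenzaldehyde | O=Cc1cc(O)c(OC)c(OC)c1 | starting material
19 | 3-hydroxy-4,5-dimethoxyphenyl formate | O=COc1cc(O)c(OC)c(OC)c1 | intermediate
20 | 4,5-dimethoxybenzene-1,3-diol | Oc1cc(O)c(OC)c(OC)c1 | intermediate
21 | 1,2-dimethoxy-3,5-bis(methoxymethoxy)benzene | COCOc1cc(OCOC)c(OC)c(OC)c1 | intermediate
22 | [3,4-dimethoxy-2,6-bis(methoxymethoxy)phenyl]lithium | [Li]c1c(OCOC)cc(OC)c(OC)c1OCOC | intermediate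
23 | [3,4-dimethoxy-2,6-bis(methoxymethoxy)phenyl][(1S,2S,6S)-3-methyl-2-(3-methylbut-2-en-1-yl)-6-phenylcyclohex-3-en-1-yl]methanol (carbinol epimers) | COCOc1cc(OC)c(OC)c(OCOC)c1C(O)[C@H]1[C@H](CC=C(C)C)C(C)=CC[C@@H]1c1ccccc1 | intermediate
24 | [3,4-dimethoxy-2,6-bis(methoxymethoxy)phenyl][(1S,2S,6S)-3-methyl-2-(3-methylbut-2-en-1-yl)-6-phenylcyclohex-3-en-1-yl]methanone | COCOc1cc(OC)c(OC)c(OCOC)c1C(=O)[C@H]1[C@H](CC=C(C)C)C(C)=CC[C@@H]1c1ccccc1 | intermediate
25 | (2,6-dihydroxy-3,4-dimethoxyphenyl)[(1S,2S,6S)-3-methyl-2-(3-methylbut-2-en-1-yl)-6-phenylcyclohex-3-en-1-yl]methanone | COc1cc(O)c(C(=O)[C@H]2[C@H](CC=C(C)C)C(C)=CC[C@@H]2c2ccccc2)c(O)c1OC | target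

**Count**

Total steps: 14. Longest linear sequence: 12 (steps 1 to 9, then 12 to 14).

**Steps most likely to fail**

Step 7. The lactone enolate may self-condense before it is silylated, or the silyl ketene acetal may decompose thermally before the strained boat rearrangement sets in. The fallback sets out from lactone 11 and uses a neutral Claisen rearrangement of a cyclic enol ether, with no enolate or silyl ketene acetal. Reduction of 11 with iBu2AlH (CH2Cl2, −78 °C) gives the lactol (4S,6R)-6-[(2E)-6-methylhepta-2,5-dien-2-yl]-4-phenyloxan-2-ol F1. Mesylation and elimination (MsCl, Et3N, CH2Cl2, 0 °C to reflux) give the enol ether (2R,4S)-2-[(2E)-6-methylhepta-2,5-dien-2-yl]-4-phenyl-3,4-dihydro-2H-pyran F2. Heating (PhMe, sealed tube, 200 °C) should rearrange this 2-alkenyl-dihydropyran through the same tether-enforced boat to the all-cis aldehyde (1R,2S,6S)-3-methyl-2-(3-methylbut-2-en-1-yl)-6-phenylcyclohex-3-ene-1-carbaldehyde F3. Pinnick oxidation (NaClO2, NaH2PO4, 2-methylbut-2-ene, t-BuOH/H2O) brings the route back at acid 14.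

Step 8. Enolisation of the doubly flanked ester may be slow, and the equilibrium may not lie far enough on the side of the all-equatorial epimer; the axial-to-equatorial gain at C1 of a cyclohexene is modest. The fallback sets out from the equilibrated mixture of 15 and 16 and separates the epimers chemically instead of relying on the equilibrium position. Saponification (LiOH, THF/MeOH/H2O, 50 °C) gives acid 14 together with (1S,2S,6S)-3-methyl-2-(3-methylbut-2-en-1-yl)-6-phenylcyclohex-3-ene-1-carboxylic acid F4. Iodolactonisation (I2, KI, NaHCO3, H2O/CH2Cl2, 0 °C, dark) should engage only 14, whose carboxylate is axial and can bridge to C3 of the ring alkene. This gives the neutral iodolactone 4-iodo-5-methyl-8-(3-methylbut-2-en-1-yl)-2-phenyl-6-oxabicyclo[3.2.1]octan-7-one F5, with iodine anti to the lactone oxygen. F4 would need both flanking groups axial to cyclise and should remain as the carboxylate. It is extracted into aqueous base and re-esterified with Me3SiCHN2, coming back to the route at 16. F5 is returned to 14 with Zn in AcOH and recycled.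

Step 12. The hindered aryllithium may deprotonate the α-branched aldehyde instead of adding to the carbonyl group. The fallback sets out from aldehyde 17 and replaces carbonyl addition by a non-basic acyl cross-coupling. Pinnick oxidation of 17 gives acid F4 (described under step 8). Treatment with 1-chloro-N,N,2-trimethylprop-1-en-1-amine (CH2Cl2, 0 °C) gives, under neutral conditions, (1S,2S,6S)-3-methyl-2-(3-methylbut-2-en-1-yl)-6-phenylcyclohex-3-ene-1-carbonyl chloride F6. Aryllithium 22 is transmetalated with ZnCl2 to [3,4-dimethoxy-2,6-bis(methoxymethoxy)phenyl]zinc chloride F7. Negishi acylation of F6 with F7 (Pd(PPh3)4, 5 mol%, THF, rt) comes back to the route at ketone 24, bypassing carbinol 23.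

**Further compounds**

F1 | step 7 | (4S,6R)-6-[(2E)-6-methylhepta-2,5-dien-2-yl]-4-phenyloxan-2-ol (both anomers) | OC1C[C@@H](c2ccccc2)C[C@H](/C(C)=C/CC=C(C)C)O1
F2 | step 7 | (2R,4S)-2-[(2E)-6-methylhepta-2,5-dien-2-yl]-4-phenyl-3,4-dihydro-2H-pyran | C1=C[C@@H](c2ccccc2)C[C@H](/C(C)=C/CC=C(C)C)O1
F3 | step 7 | (1R,2S,6S)-3-methyl-2-(3-methylbut-2-en-1-yl)-6-phenylcyclohex-3-ene-1-carbaldehyde (all cis) | O=C[C@@H]1[C@H](CC=C(C)C)C(C)=CC[C@@H]1c1ccccc1
F4 | step 8 | (1S,2S,6S)-3-methyl-2-(3-methylbut-2-en-1-yl)-6-phenylcyclohex-3-ene-1-carboxylic acid | OC(=O)[C@H]1[C@H](CC=C(C)C)C(C)=CC[C@@H]1c1ccccc1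
F5 | step 8 | 4-iodo-5-methyl-8-(3-methylbut-2-en-1-yl)-2-phenyl-6-oxabicyclo[3.2.1]octan-7-one (iodine anti to the lactone oxygen) | O=C1O[C@]2(C)[C@@H](I)C[C@H](c3ccccc3)[C@H]1[C@@H]2CC=C(C)C
F6 | step 12 | (1S,2S,6S)-3-methyl-2-(3-methylbut-2-en-1-yl)-6-phenylcyclohex-3-ene-1-carbonyl chloride | ClC(=O)[C@H]1[C@H](CC=C(C)C)C(C)=CC[C@@H]1c1ccccc1
F7 | step 12 | [3,4-dimethoxy-2,6-bis(methoxymethoxy)phenyl]zinc chloride | Cl[Zn]c1c(OCOC)cc(OC)c(OC)c1OCOC
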